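**Retrosynthetic overview**

1. The ring A benzyl group on C3 comes off last: aldol condensation of the finished lactone with protected vanillin, hydrogenation of the (E)-benzylidene from the face opposite the C4 arm (3,4-cis), then global desilylation.
2. The strategy rests on the lactone ring (O1, C2 carbonyl, C3, C4, C5): C5 carries ring B and O1 (donor end) and C3 is α to the C2 carbonyl (acceptor end). Joining C3 to C5 gives a cyclopropane standing on C4, a 2-(silyloxymethyl)-3-arylcyclopropanecarboxylic acid; acid-catalysed scission of that C3–C5 bond with capture of C5 by the carboxyl oxygen (O1–C5) gives the 4,5-trans lactone.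
3. The cyclopropane acid comes from hydroxide opening and O-silylation of a 6-aryl-3-oxabicyclo[3.1.0]hexan-2-one, made by enantioselective intramolecular cyclopropanation of the (E)-cinnamyl diazoacetate derived from methyl ferulate; this sets C4.
4. Ring order: cyclopropane plus a temporary lactone (step 5), temporary lactone opened (step 6), final lactone by cyclopropane scission (step 7); rings A and B are bought in with vanillin and methyl ferulate.

Key step: step 7

Remark on the chemistry: Rh2(4S-MPPIM)4 is assumed to give the (1R,5S,6S) bicyclic lactone, the sense these (S)-configured dirhodium carboxamidates show with allylic diazoacetates; if the opposite sense were found, Rh2(4R-MPPIM)4 would be used with no other change.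

**Route**

Step 1
Reactants: 1 methyl (E)-ferulate
Product: 2 methyl (2E)-3-[3-methoxy-4-(triisopropylsilyloxy)phenyl]prop-2-enoate
Conditions: TIPSCl, imidazole, DMF, rt
Reagents that add atoms: triisopropylsilyl chloride (TIPSCl), CC(C)[Si](Cl)(C(C)C)C(C)C
Why: Imidazole-mediated O-silylation of the phenol; TIPS is chosen because an aryl TIPS ether should outlast the hydroxide, triflic acid and lithium amide steps ahead, where an aryl TBS ether would be at risk.

Step 2
Reactants: 2 methyl (2E)-3-[3-methoxy-4-(triisopropylsilyloxy)phenyl]prop-2-enoate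
Product: 3 (2E)-3-[3-methoxy-4-(triisopropylsilyloxy)phenyl]prop-2-en-1-ol
Conditions: i-Bu2AlH (2.5 equiv), CH2Cl2, −78 to 0 °C; aq. potassium sodium tartrate
Reagents that add atoms: none
Why: 1,2-Reduction of the α,β-unsaturated ester by i-Bu2AlH at low temperature should give the allylic alcohol with the E-alkene and the aryl silyl ether untouched.

Step 3
Reactants: 3 (2E)-3-[3-methoxy-4-(triisopropylsilyloxy)phenyl]prop-2-en-1-ol; 4 bromoacetyl bromide
Product: 5 (2E)-3-[3-methoxy-4-(triisopropylsilyloxy)phenyl]prop-2-en-1-yl bromoacetate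
Conditions: NaHCO3, MeCN, 0 °C
Reagents that add atoms: none
Why: O-Acylation of the primary allylic alcohol at the acyl bromide terminus, with NaHCO3 as a mild HBr scavenger so that the ionisable p-silyloxycinnamyl ester is not exposed to acid.

Step 4
Reactants: 5 (2E)-3-[3-methoxy-4-(triisopropylsilyloxy)phenyl]prop-2-en-1-yl bromoacetate
Product: 7 (2E)-3-[3-methoxy-4-(triisopropylsilyloxy)phenyl]prop-2-en-1-yl diazoacetate, via N-alkylated ditosylhydrazide 6 (not isolated)
Conditions: TsNHNHTs (2 equiv), DBU (5 equiv), THF, 0 °C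
Reagents that add atoms: N,N'-bis(p-toluenesulfonyl)hydrazine, Cc1ccc(cc1)S(=O)(=O)NNS(=O)(=O)c1ccc(C)cc1
Why: Diazoacetate synthesis by the ditosylhydrazine method: the hydrazide anion displaces bromide (SN2) and DBU then expels two sulfinates, conditions that leave the ester, the alkene and the silyl ether alone.

Step 5
Reactants: 7 (2E)-3-[3-methoxy-4-(triisopropylsilyloxy)phenyl]prop-2-en-1-yl diazoacetate
Product: 8 (1R,5S,6S)-6-[3-methoxy-4-(triisopropylsilyloxy)phenyl]-3-oxabicyclo[3.1.0]hexan-2-one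
Conditions: Rh2(4S-MPPIM)4 (1 mol %), CH2Cl2, reflux, slow addition of 7
Reagents that add atoms: none
Why: Intramolecular cyclopropanation by the rhodium carbenoid: the tether enforces the cis ring fusion, the E-alkene geometry is transferred stereospecifically so that the aryl group ends exo (trans to both fusion substituents), and the chiral carboxamidate ligands, suited to trans-disubstituted allylic diazoacetates, select the alkene face and so set C1, C5 and C6 together.

Step 6
Reactants: 8 (1R,5S,6S)-6-[3-methoxy-4-(triisopropylsilyloxy)phenyl]-3-oxabicyclo[3.1.0]hexan-2-one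
Product: 11 (1R,2S,3S)-2-[(tert-butyldiphenylsilyloxy)methyl]-3-[3-methoxy-4-(triisopropylsilyloxy)phenyl]cyclopropane-1-carboxylic acid, via sodium hydroxy carboxylate 9 (not isolated), via silyl ether silyl ester 10 (not isolated)
Conditions: NaOH (1.05 equiv), THF/H2O, 0 °C to rt; evaporate, toluene azeotrope; TBDPSCl (2.5 equiv), imidazole, DMF, rt; K2CO3, MeOH/THF/H2O, 0 °C; KH2PO4 to pH 5
Reagents that add atoms: sodium hydroxide, [Na+].[OH-]; tert-butyldiphenylsilyl chloride (TBDPSCl), CC(C)(C)[Si](Cl)(c1ccccc1)c1ccccc1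
Why: Saponification of the strained lactone gives the cis-hydroxy carboxylate, which is silylated as the salt so that it is never acidified and cannot relactonise, and the silyl ester formed alongside is cleaved selectively by brief carbonate methanolysis, the three stereocentres not being touched.

Step 7
Reactants: 11 (1R,2S,3S)-2-[(tert-butyldiphenylsilyloxy)methyl]-3-[3-methoxy-4-(triisopropylsilyloxy)phenyl]cyclopropane-1-carboxylic acid
Product: 12 (4S,5R)-4-[(tert-butyldiphenylsilyloxy)methyl]-5-[3-methoxy-4-(triisopropylsilyloxy)phenyl]oxolan-2-one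
Conditions: CF3SO3H (10 mol %), CH2Cl2, −40 to 0 °C; Et3N quench
Reagents that add atoms: none
Why: Protonation of the carboxyl group polarises the cyclopropane bond that joins the acceptor carbon to the donor carbon (C3–C5 in lactone numbering); it breaks heterolytically with release of ring strain, the 4-silyloxy-3-methoxyphenyl ring taking the charge as a benzylic, quinone-methide-like cation while the other end becomes the acid enol, which tautomerises to the C3 methylene. The closest known reaction type is the acid-mediated isomerisation of 2-arylcyclopropanecarboxylic acids (donor–acceptor cyclopropanes) to γ-aryl-γ-butyrolactones. The carboxyl oxygen closes the one ring formed, the lactone, by 5-exo-trig attack on the cationic C5, making the O1–C5 bond. C4 takes no part in any bond change and keeps the configuration set in step 5, and C5 is created at the capture, the oxygen arriving on the face of the planar cation opposite the C4 silyloxymethyl arm. The step needs scission of C3–C5 and not of C4–C5, and 4,5-trans capture: the first is secured because only the C3–C5 bond is flanked by both donor and acceptor, the second by the arm shielding one face and by reversible re-ionisation of the benzylic C5–O1 bond, which should drain any cis lactone to the more stable trans isomer.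

Step 8
Reactants: 13 vanillin
Product: 14 3-methoxy-4-(triisopropylsilyloxy)benzaldehyde
Conditions: TIPSCl, imidazole, DMF, rt
Reagents that add atoms: triisopropylsilyl chloride (TIPSCl), CC(C)[Si](Cl)(C(C)C)C(C)C
Why: Imidazole-mediated silylation of the phenol gives the ring A aldehyde with the same protecting group as ring B, so that one fluoride treatment can finish the synthesis.

Step 9
Reactants: 12 (4S,5R)-4-[(tert-butyldiphenylsilyloxy)methyl]-5-[3-methoxy-4-(triisopropylsilyloxy)phenyl]oxolan-2-one; 14 3-methoxy-4-(triisopropylsilyloxy)benzaldehyde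
Product: 15 (4S,5R)-4-[(tert-butyldiphenylsilyloxy)methyl]-3-{hydroxy[3-methoxy-4-(triisopropylsilyloxy)phenyl]methyl}-5-[3-methoxy-4-(triisopropylsilyloxy)phenyl]oxolan-2-one, mixture of epimers at C3 and at the carbinol carbon
Conditions: LiN(SiMe3)2 (1.1 equiv), THF, −78 °C; then 14; aq. NH4Cl
Reagents that add atoms: none
Why: Aldol addition of the lithium enolate, which can form only at C3; C4 and C5 carry no acidic hydrogen and no β-leaving group, and the two new centres are erased in step 10, so their ratio is of no consequence.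

Step 10
Reactants: 15 aldol adducts (epimer mixture)
Product: 17 (3E,4S,5R)-4-[(tert-butyldiphenylsilyloxy)methyl]-3-[3-methoxy-4-(triisopropylsilyloxy)benzylidene]-5-[3-methoxy-4-(triisopropylsilyloxy)phenyl]oxolan-2-one, via mesylate 16 (not isolated)
Conditions: MsCl, Et3N, CH2Cl2, 0 °C; then DBU, rt
Reagents that add atoms: none
Why: Mesylation followed by DBU-promoted E1cB elimination should funnel both carbinol epimers to the conjugated (E)-benzylidene lactone, the more stable isomer, with a short exposure to base so that the alkene does not move into the ring.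

Step 11
Reactants: 17 (3E,4S,5R)-benzylidene lactone
Product: 18 (3S,4S,5R)-4-[(tert-butyldiphenylsilyloxy)methyl]-3-[3-methoxy-4-(triisopropylsilyloxy)benzyl]-5-[3-methoxy-4-(triisopropylsilyloxy)phenyl]oxolan-2-one
Conditions: H2 (1 atm), 5% Rh/Al2O3, EtOAc, rt
Reagents that add atoms: none
Why: Heterogeneous syn-hydrogenation of the exocyclic alkene: allylic 1,3-strain from the (E)-aryl group turns the C4 silyloxymethyl arm pseudo-axial so that it covers one face, hydrogen adds to the other and the benzyl group ends cis to the arm (3S), while Rh/Al2O3 is chosen for its low tendency to hydrogenolyse the benzylic C5–O1 bond.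

Step 12
Reactants: 18 (3S,4S,5R)-tris-silyl lactone
Product: 19 (3S,4S,5R)-5-(4-hydroxy-3-methoxyphenyl)-3-[(4-hydroxy-3-methoxyphenyl)methyl]-4-(hydroxymethyl)oxolan-2-one (target)
Conditions: Bu4NF/AcOH (1:1), THF, 0 °C to rt
Reagents that add atoms: none
Why: Fluoride cleavage of the two aryl O–Si bonds and the primary O–Si bond; the acetic acid buffer keeps the medium from epimerising the cis C3 centre or letting the freed C4 hydroxymethyl group translactonise.

**Compound list**

1 | methyl (E)-ferulate, methyl (2E)-3-(4-hydroxy-3-methoxyphenyl)prop-2-enoate | COC(=O)/C=C/c1ccc(O)c(OC)c1 | starting material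
2 | methyl (2E)-3-[3-methoxy-4-(triisopropylsilyloxy)phenyl]prop-2-enoate | COC(=O)/C=C/c1ccc(O[Si](C(C)C)(C(C)C)C(C)C)c(OC)c1 | intermediate
3 | (2E)-3-[3-methoxy-4-(triisopropylsilyloxy)phenyl]prop-2-en-1-ol | OC/C=C/c1ccc(O[Si](C(C)C)(C(C)C)C(C)C)c(OC)c1 | intermediate
4 | bromoacetyl bromide | BrCC(Br)=O | starting material
5 | (2E)-3-[3-methoxy-4-(triisopropylsilyloxy)phenyl]prop-2-en-1-yl bromoacetate | BrCC(=O)OC/C=C/c1ccc(O[Si](C(C)C)(C(C)C)C(C)C)c(OC)c1 | intermediate
6 | (2E)-3-[3-methoxy-4-(triisopropylsilyloxy)phenyl]prop-2-en-1-yl [1,2-bis(p-toluenesulfonyl)hydrazin-1-yl]acetate | O=C(CN(NS(=O)(=O)c1ccc(C)cc1)S(=O)(=O)c1ccc(C)cc1)OC/C=C/c1ccc(O[Si](C(C)C)(C(C)C)C(C)C)c(OC)c1 | intermediate (not isolated)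
7 | (2E)-3-[3-methoxy-4-(triisopropylsilyloxy)phenyl]prop-2-en-1-yl diazoacetate | [N-]=[N+]=CC(=O)OC/C=C/c1ccc(O[Si](C(C)C)(C(C)C)C(C)C)c(OC)c1 | intermediate
8 | (1R,5S,6S)-6-[3-methoxy-4-(triisopropylsilyloxy)phenyl]-3-oxabicyclo[3.1.0]hexan-2-one (aryl exo) | O=C1[C@H]2[C@@H](CO1)[C@@H]2c1ccc(O[Si](C(C)C)(C(C)C)C(C)C)c(OC)c1 | intermediate
9 | sodium (1R,2S,3S)-2-(hydroxymethyl)-3-[3-methoxy-4-(triisopropylsilyloxy)phenyl]cyclopropane-1-carboxylate | [Na+].[O-]C(=O)[C@H]1[C@@H](CO)[C@@H]1c1ccc(O[Si](C(C)C)(C(C)C)C(C)C)c(OC)c1 | intermediate (not isolated)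
10 | tert-butyldiphenylsilyl (1R,2S,3S)-2-[(tert-butyldiphenylsilyloxy)methyl]-3-[3-methoxy-4-(triisopropylsilyloxy)phenyl]cyclopropane-1-carboxylate | CC(C)(C)[Si](OC(=O)[C@H]1[C@@H](CO[Si](c2ccccc2)(c2ccccc2)C(C)(C)C)[C@@H]1c1ccc(O[Si](C(C)C)(C(C)C)C(C)C)c(OC)c1)(c1ccccc1)c1ccccc1 | intermediate (not isolated)
11 | (1R,2S,3S)-2-[(tert-butyldiphenylsilyloxy)methyl]-3-[3-methoxy-4-(triisopropylsilyloxy)phenyl]cyclopropane-1-carboxylic acid (carboxyl and CH2O arm cis, aryl trans to both) | OC(=O)[C@H]1[C@@H](CO[Si](c2ccccc2)(c2ccccc2)C(C)(C)C)[C@@H]1c1ccc(O[Si](C(C)C)(C(C)C)C(C)C)c(OC)c1 | intermediate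
12 | (4S,5R)-4-[(tert-butyldiphenylsilyloxy)methyl]-5-[3-methoxy-4-(triisopropylsilyloxy)phenyl]oxolan-2-one (4,5-trans) | O=C1C[C@@H](CO[Si](c2ccccc2)(c2ccccc2)C(C)(C)C)[C@H](c2ccc(O[Si](C(C)C)(C(C)C)C(C)C)c(OC)c2)O1 | intermediate
13 | vanillin | O=Cc1ccc(O)c(OC)c1 | starting material
14 | 3-methoxy-4-(triisopropylsilyloxy)benzaldehyde | O=Cc1ccc(O[Si](C(C)C)(C(C)C)C(C)C)c(OC)c1 | intermediate
15 | (4S,5R)-4-[(tert-butyldiphenylsilyloxy)methyl]-3-{hydroxy[3-methoxy-4-(triisopropylsilyloxy)phenyl]methyl}-5-[3-methoxy-4-(triisopropylsilyloxy)phenyl]oxolan-2-one, epimer mixture at C3 and the carbinol carbon | O=C1C(C(O)c2ccc(O[Si](C(C)C)(C(C)C)C(C)C)c(OC)c2)[C@@H](CO[Si](c2ccccc2)(c2ccccc2)C(C)(C)C)[C@H](c2ccc(O[Si](C(C)C)(C(C)C)C(C)C)c(OC)c2)O1 | intermediate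
16 | methanesulfonate of 15 at the carbinol oxygen, epimer mixture | O=C1C(C(OS(C)(=O)=O)c2ccc(O[Si](C(C)C)(C(C)C)C(C)C)c(OC)c2)[C@@H](CO[Si](c2ccccc2)(c2ccccc2)C(C)(C)C)[C@H](c2ccc(O[Si](C(C)C)(C(C)C)C(C)C)c(OC)c2)O1 | intermediate (not isolated)
17 | (3E,4S,5R)-4-[(tert-butyldiphenylsilyloxy)methyl]-3-[3-methoxy-4-(triisopropylsilyloxy)benzylidene]-5-[3-methoxy-4-(triisopropylsilyloxy)phenyl]oxolan-2-one | O=C1/C(=C/c2ccc(O[Si](C(C)C)(C(C)C)C(C)C)c(OC)c2)[C@@H](CO[Si](c2ccccc2)(c2ccccc2)C(C)(C)C)[C@H](c2ccc(O[Si](C(C)C)(C(C)C)C(C)C)c(OC)c2)O1 | intermediate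
18 | (3S,4S,5R)-4-[(tert-butyldiphenylsilyloxy)methyl]-3-[3-methoxy-4-(triisopropylsilyloxy)benzyl]-5-[3-methoxy-4-(triisopropylsilyloxy)phenyl]oxolan-2-one (3,4-cis, 4,5-trans) | COc1cc(C[C@@H]2C(=O)O[C@@H](c3ccc(O[Si](C(C)C)(C(C)C)C(C)C)c(OC)c3)[C@@H]2CO[Si](c4ccccc4)(c5ccccc5)C(C)(C)C)ccc1O[Si](C(C)C)(C(C)C)C(C)C | intermediate
19 | (3S,4S,5R)-5-(4-hydroxy-3-methoxyphenyl)-3-[(4-hydroxy-3-methoxyphenyl)methyl]-4-(hydroxymethyl)oxolan-2-one | COc1cc(C[C@@H]2C(=O)O[C@@H](c3ccc(O)c(OC)c3)[C@@H]2CO)ccc1O | target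

**Step count**

Total steps: 12. Longest linear sequence: 11 steps (steps 1 to 7, then 9 to 12); step 8 is a one-step side branch.

**Steps most likely to fail**

Step 7 (cyclopropane scission with lactonisation). The cyclopropane may open at the C4–C5 bond instead of C3–C5, after which the silyl ether oxygen and not the carboxyl group would trap the cation. The acid may also strip the silyl ether, the benzylic cation may oligomerise on the electron-rich arenes, and the cis/trans equilibration at C5 may stop short. The fallback builds the same lactone by an aldol route and no longer uses the cyclopropane. It sets out from aldehyde 14, which can serve as the ring B aldehyde because both aryl groups are the same, and returns at 12. (R)-4-Benzyl-1,3-oxazolidin-2-one is N-acylated (n-BuLi, then methyl 4-chloro-4-oxobutanoate, THF, −78 °C) to (4R)-4-benzyl-3-(4-methoxy-4-oxobutanoyl)-1,3-oxazolidin-2-one F1. Its (Z)-boron enolate (Bu2BOTf, i-Pr2NEt, CH2Cl2, −78 to 0 °C) should add to 14 in an Evans syn-aldol reaction to give methyl (3R,4R)-3-[(4R)-4-benzyl-2-oxo-1,3-oxazolidine-3-carbonyl]-4-hydroxy-4-[3-methoxy-4-(triisopropylsilyloxy)phenyl]butanoate F2. The γ-hydroxy ester is closed (cat. TsOH, toluene, rt) to the trans lactone imide (4R)-4-benzyl-3-{(2R,3R)-2-[3-methoxy-4-(triisopropylsilyloxy)phenyl]-5-oxooxolane-3-carbonyl}-1,3-oxazolidin-2-one F3, the syn adduct mapping onto the 4,5-trans lactone. Reductive removal of the auxiliary (NaBH4, THF/H2O, 0 °C), which should spare the less electrophilic lactone, gives (4S,5R)-4-(hydroxymethyl)-5-[3-methoxy-4-(triisopropylsilyloxy)phenyl]oxolan-2-one F4. Silylation (TBDPSCl, imidazole, DMF) then gives 12.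

Step 11 (hydrogenation). Facial selectivity may be poor because the C5 aryl group, lying on the face opposite the C4 arm, partly blocks the face from which hydrogen must come; migration of the alkene into the ring or hydrogenolysis of the benzylic C5–O1 bond may also intervene. The fallback replaces hydrogen delivery by enolate alkylation and kinetic protonation. It sets out from 12 (with 14 as the source of the benzyl unit) and returns at 18. Aldehyde 14 is reduced (NaBH4, MeOH, 0 °C) to [3-methoxy-4-(triisopropylsilyloxy)phenyl]methanol F5 and converted (PBr3, Et2O, 0 °C) into 4-(bromomethyl)-2-methoxy-1-(triisopropylsilyloxy)benzene F6. The lithium enolate of 12 (LiN(SiMe3)2, THF, −78 °C) is alkylated with F6 anti to the C4 arm to give the 3,4-trans lactone (3R,4S,5R)-4-[(tert-butyldiphenylsilyloxy)methyl]-3-[3-methoxy-4-(triisopropylsilyloxy)benzyl]-5-[3-methoxy-4-(triisopropylsilyloxy)phenyl]oxolan-2-one F7. F7 is deprotonated again (LiN(SiMe3)2, THF, −78 °C) and the enolate is quenched cold with the bulky proton donor 2,6-di-tert-butyl-4-methylphenol. The proton should arrive anti to the C4 arm, turning the benzyl group cis to it and giving 18.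

Step 6 (lactone opening and silylation). The hydroxy carboxylate may close back to lactone 8 during drying, silylation or work-up, and hydroxide may cleave the aryl silyl ether. The fallback opens the lactone by aminolysis so that no free hydroxy acid or hydroxide is involved. It sets out from 8 and returns at 11. Lactone 8 is opened with MeNH(OMe)·HCl and i-PrMgCl (THF, −20 °C) to (1R,2S,3S)-2-(hydroxymethyl)-N-methoxy-N-methyl-3-[3-methoxy-4-(triisopropylsilyloxy)phenyl]cyclopropane-1-carboxamide F8. This is silylated at once (TBDPSCl, imidazole, DMF) to (1R,2S,3S)-2-[(tert-butyldiphenylsilyloxy)methyl]-N-methoxy-N-methyl-3-[3-methoxy-4-(triisopropylsilyloxy)phenyl]cyclopropane-1-carboxamide F9. Reduction (i-Bu2AlH, THF, −78 °C) gives (1R,2S,3S)-2-[(tert-butyldiphenylsilyloxy)methyl]-3-[3-methoxy-4-(triisopropylsilyloxy)phenyl]cyclopropane-1-carbaldehyde F10, and Pinnick oxidation (NaClO2, NaH2PO4, 2-methyl-2-butene, t-BuOH/H2O) gives acid 11. Epimerisation next to the formyl group would not matter, since that carbon becomes the C3 methylene in step 7.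

**Further compounds**

F1 | step 7 | (4R)-4-benzyl-3-(4-methoxy-4-oxobutanoyl)-1,3-oxazolidin-2-one | COC(=O)CCC(=O)N1[C@H](Cc2ccccc2)COC1=O
F2 | step 7 | methyl (3R,4R)-3-[(4R)-4-benzyl-2-oxo-1,3-oxazolidine-3-carbonyl]-4-hydroxy-4-[3-methoxy-4-(triisopropylsilyloxy)phenyl]butanoate | COC(=O)C[C@@H](C(=O)N1[C@H](Cc2ccccc2)COC1=O)[C@@H](O)c1ccc(O[Si](C(C)C)(C(C)C)C(C)C)c(OC)c1
F3 | step 7 | (4R)-4-benzyl-3-{(2R,3R)-2-[3-methoxy-4-(triisopropylsilyloxy)phenyl]-5-oxooxolane-3-carbonyl}-1,3-oxazolidin-2-one | O=C1C[C@@H](C(=O)N2[C@H](Cc3ccccc3)COC2=O)[C@H](c2ccc(O[Si](C(C)C)(C(C)C)C(C)C)c(OC)c2)O1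
F4 | step 7 | (4S,5R)-4-(hydroxymethyl)-5-[3-methoxy-4-(triisopropylsilyloxy)phenyl]oxolan-2-one | O=C1C[C@@H](CO)[C@H](c2ccc(O[Si](C(C)C)(C(C)C)C(C)C)c(OC)c2)O1
F5 | step 11 | [3-methoxy-4-(triisopropylsilyloxy)phenyl]methanol | OCc1ccc(O[Si](C(C)C)(C(C)C)C(C)C)c(OC)c1
F6 | step 11 | 4-(bromomethyl)-2-methoxy-1-(triisopropylsilyloxy)benzene | BrCc1ccc(O[Si](C(C)C)(C(C)C)C(C)C)c(OC)c1
F7 | step 11 | (3R,4S,5R)-4-[(tert-butyldiphenylsilyloxy)methyl]-3-[3-methoxy-4-(triisopropylsilyloxy)benzyl]-5-[3-methoxy-4-(triisopropylsilyloxy)phenyl]oxolan-2-one | COc1cc(C[C@H]2C(=O)O[C@@H](c3ccc(O[Si](C(C)C)(C(C)C)C(C)C)c(OC)c3)[C@@H]2CO[Si](c4ccccc4)(c5ccccc5)C(C)(C)C)ccc1O[Si](C(C)C)(C(C)C)C(C)C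
F8 | step 6 | (1R,2S,3S)-2-(hydroxymethyl)-N-methoxy-N-methyl-3-[3-methoxy-4-(triisopropylsilyloxy)phenyl]cyclopropane-1-carboxamide | CON(C)C(=O)[C@H]1[C@@H](CO)[C@@H]1c1ccc(O[Si](C(C)C)(C(C)C)C(C)C)c(OC)c1
F9 | step 6 | (1R,2S,3S)-2-[(tert-butyldiphenylsilyloxy)methyl]-N-methoxy-N-methyl-3-[3-methoxy-4-(triisopropylsilyloxy)phenyl]cyclopropane-1-carboxamide | CON(C)C(=O)[C@H]1[C@@H](CO[Si](c2ccccc2)(c2ccccc2)C(C)(C)C)[C@@H]1c1ccc(O[Si](C(C)C)(C(C)C)C(C)C)c(OC)c1
F10 | step 6 | (1R,2S,3S)-2-[(tert-butyldiphenylsilyloxy)methyl]-3-[3-methoxy-4-(triisopropylsilyloxy)phenyl]cyclopropane-1-carbaldehyde | O=C[C@H]1[C@@H](CO[Si](c2ccccc2)(c2ccccc2)C(C)(C)C)[C@@H]1c1ccc(O[Si](C(C)C)(C(C)C)C(C)C)c(OC)c1
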